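The numbers stand for no real mixture; the flask was simulated.

In a one-step world the starting material has a single road, to the single ring, and the clock of that step gives the yield. This flask has more roads, and two chemists dispute what they cost.

| setting | summer | winter | dusk | noon |
|---|---|---|---|---|
| starting material | 1.5 M | 1.5 M | 1.5 M | 1.5 M |
| time | 80 min | 80 min | 80 min | 80 min |
| remark | at 90 °C until 15 min, from then on at 150 °C |  |  |  |
| temperature |  | 150 °C | 120 °C | 90 °C |

    starting material → single ring (k1 = 2.1 × 10⁻⁴ /s, Ea1 = 102 kJ/mol)
    2 starting material → open dimer (k2 = 0.0013 /M/s, Ea2 = 59.0 kJ/mol)
    starting material + open dimer → open trimer (k3 = 4.9 × 10⁻⁵ /M/s, Ea3 = 80.0 kJ/mol)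
    open dimer → ring dimer (k4 = 9.2 × 10⁻⁵ /s, Ea4 = 118 kJ/mol)
    crystals ⇌ single ring, rate k5*(cs5 - [single ring]) while solid is left; crystals form when [single ring] > cs5 (cs5 = 19 mM, k5 = 0.012 /s)
    (constants at 90 °C)

- in percentages every species weighs as the starting material in it: one open dimer or ring dimer counts as two
- in percentages every species weighs as the starting material in it: one open trimer counts as three
- for single ring the crystals are counted in
- a doubled species enters its step squared and goes two at a time
- as a solid, counted per litre of solution: crystals
- constants are those at 90 °C; use the activation energies for any other temperature

1. the best flask by amount of single ring, in percent of the starting material charged; "all alike" if 1.5 percentage points covers them all (summer / winter / dusk / noon / all alike)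
2. amount of single ring at the end, in percent of the starting material charged, summer
3. amount of single ring at the end, in percent of the starting material charged, winter
4. amount of single ring at the end, in percent of the starting material charged, dusk
5. amount of single ring at the end, in percent of the starting material charged, noon

The first chemist keeps the one-step view. Ring closure has a half-life of 55.0 min at 90 °C, so noon closes 63.5% of its charge in 80 min. At 150 °C that half-life is 0.457 min, so winter closes the whole charge.

The second chemist says the clock is the wrong question: two steps share the starting material. I side with the second and reckon by hand.

Write f for the fraction of the charge still unreacted. Ring closure uses it in proportion to f, and dimerisation in proportion to f squared. So the next bit of starting material reaches the single ring with the share r/(r+f). Take the quantity 0.0538, reckoned at 90 °C: this is the ring ratio r, the constant of ring closure divided by 2 times the dimerisation constant and the starting concentration. It is the flask's selectivity factor. At a held temperature r stays frozen while f falls.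

I drop the open trimer and sum the shares from f equal to one down to zero. The yield at the end of the road is then r ln(1 + 1/r), and time has left the formula.

At 90 °C this gives 16.0%. Going to 150 °C speeds ring closure by 120 and dimerisation by 16, a gain for the ring. So r rises to 0.406, and winter's yield is 50.4%.

The forecast is the second chemist's number. It names winter as best, at 49.9% within 48.8% to 50.6%. It gives dusk 31%, summer 23.4% and noon 13.3%, on the ground that “the flask that is hot from the start wins”. My winter figure differs from it: 50.4% stands above 49.9%. My noon figure of 16.0% also stands above 13.3%, and mine is reckoned for f at zero, not for the reading at 80 min.

The simulation gives winter as best, at 50.1%, with dusk 31.2%, summer 23.3% and noon 13.5%. The share view wins.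

The one-step view belongs where r stands far above f from the start, so that the share r/(r+f) nears one. The neighbour of summer charged at 0.38 M moves that way, reading 52.6% against 23.3%. At the start of summer, dimerisation used starting material 19 times as fast as ring closure, the inverse of r at 90 °C. Winter's r gave 50.4% against 50.1%. Noon's ring ratio gives 16.0%, and noon read 13.5% at 80 min with 2.7% unreacted, then 15.6% after 800 min.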